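**Retrosynthetic overview**
1. Endgame: one global hydrogenolysis (twelve benzyl ethers, one diphenylmethylene ketal, two blocking bromines), preceded by a Friedel–Crafts union of C4 of an activated, C8-capped epicatechin with C6 of the complete lower flavan.
2. Key disconnection: ring C of the lower flavan is cut at C4–C3 and O1–C2 into an o-quinone methide of ring A and a (Z)-enol gallate of the ring B arylacetaldehyde that already carries both galloyl esters; a chiral phosphoric acid is to set (2R,3R).
3. Enabling feature: C4 of the lower unit is an unsubstituted CH2 on ring A ortho to the ring oxygen (O1–C8a–C4a–C4 is a latent o-quinone methide), and the C2 aryl and C3 O-galloyl groups are cis (a Z-styrenyl gallate). Bromine at C8 blocks self-condensation in the key step and later steers the coupling to C6.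
4. Fragments: dienophile from 3,4,5-trihydroxybenzaldehyde (ketal, alkyne, aryl gallate, ruthenium-catalysed Z-selective acid addition); methide precursor from 3,5-bis(benzyloxy)phenol (ortho-formylation, bromination, reduction); electrophile from (−)-epicatechin.
5. Ring order: temporary dioxole on ring B first, ring C of the lower unit in the key step; all other rings are bought; the interflavan bond is made last before deprotection.

Key step: step 8

Remarks: flavan locants (O1, C2–C4, C4a, C5–C8, C8a; primed locants for ring B) are used for both units. Assumption: the sense of induction of the chiral phosphoric acid in step 8 cannot be predicted with certainty; the route is written for the catalyst enantiomer that gives (2R,3R)-13 in a screen.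

**Route**

Step 1
Reactants: 1 3,4,5-trihydroxybenzaldehyde
Product: 2 7-hydroxy-2,2-diphenyl-1,3-benzodioxole-5-carbaldehyde
Conditions: Ph2CCl2 (1.1 equiv), K2CO3, MeCN, rt
Reagents that add atoms: dichlorodiphenylmethane ClC(Cl)(c1ccccc1)c1ccccc1
Why: Ketalisation of a catechol with a gem-dichloride, in which only two adjacent hydroxyls can close the five-membered dioxole, so that one phenol (the later 3'-oxygen of ring B) stays free and the para-oxygen becomes locked coplanar with the arene.

Step 2
Reactants: 2 7-hydroxy-2,2-diphenyl-1,3-benzodioxole-5-carbaldehyde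
Product: 3 6-ethynyl-2,2-diphenyl-1,3-benzodioxol-4-ol
Conditions: Ohira–Bestmann reagent, K2CO3, MeOH, 0 °C to rt
Reagents that add atoms: dimethyl (1-diazo-2-oxopropyl)phosphonate COP(=O)(OC)C(=[N+]=[N-])C(C)=O
Why: Ohira–Bestmann (Seyferth–Gilbert) homologation turns the aldehyde into the terminal alkyne under conditions that a meta-phenoxide tolerates.

Step 3
Reactants: 3 6-ethynyl-2,2-diphenyl-1,3-benzodioxol-4-ol; 4 3,4,5-tris(benzyloxy)benzoyl chloride
Product: 5 6-ethynyl-2,2-diphenyl-1,3-benzodioxol-4-yl 3,4,5-tris(benzyloxy)benzoate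
Conditions: Et3N, DMAP (cat.), CH2Cl2, 0 °C to rt
Reagents that add atoms: none
Why: DMAP-catalysed acylation of the phenol by the acid chloride installs the ring B gallate before the base-sensitive enol ester exists.

Step 4
Reactants: 5 6-ethynyl-2,2-diphenyl-1,3-benzodioxol-4-yl 3,4,5-tris(benzyloxy)benzoate; 6 3,4,5-tris(benzyloxy)benzoic acid
Product: 7 (Z)-2-[7-{[3,4,5-tris(benzyloxy)benzoyl]oxy}-2,2-diphenyl-1,3-benzodioxol-5-yl]ethenyl 3,4,5-tris(benzyloxy)benzoate
Conditions: [RuCl2(p-cymene)]2 (2 mol%), P(4-ClC6H4)3 (6 mol%), DMAP (8 mol%), toluene, 60 °C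
Reagents that add atoms: none
Why: Ruthenium-catalysed anti-Markovnikov addition of a carboxylic acid to a terminal alkyne (carboxylate attack at the terminal carbon of a ruthenium vinylidene) should give the enol ester with Z geometry, which later becomes the 2,3-cis relation.

Step 5
Reactants: 8 3,5-bis(benzyloxy)phenol
Product: 9 2-hydroxy-4,6-bis(benzyloxy)benzaldehyde
Conditions: MgCl2, Et3N, (CH2O)n, MeCN, reflux
Reagents that add atoms: paraformaldehyde (as formaldehyde) C=O
Why: Casnati–Skattebøl ortho-formylation (the magnesium phenoxide directs formaldehyde to the ortho carbon and a second formaldehyde takes the hydride) brings in the future C4 carbon at one of the two equivalent positions next to the free phenol.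

Step 6
Reactants: 9 2-hydroxy-4,6-bis(benzyloxy)benzaldehyde
Product: 10 3-bromo-2-hydroxy-4,6-bis(benzyloxy)benzaldehyde
Conditions: NBS (1.0 equiv), CH2Cl2, −20 to 0 °C
Reagents that add atoms: N-bromosuccinimide O=C1CCC(=O)N1Br
Why: Electrophilic aromatic bromination should go to the open position ortho to the free phenol, which is less hindered than the position between the two benzyloxy groups, and so blocks the future C8 (assignment to be confirmed by NOE).

Step 7
Reactants: 10 3-bromo-2-hydroxy-4,6-bis(benzyloxy)benzaldehyde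
Product: 11 2-bromo-3,5-bis(benzyloxy)-6-(hydroxymethyl)phenol
Conditions: NaBH4, THF/MeOH, 0 °C; pH 7 work-up, used at once
Reagents that add atoms: none
Why: Borohydride reduction of the aldehyde gives the salicyl alcohol that serves as o-quinone methide precursor, which is acid-labile and is therefore worked up neutral and not stored.

Step 8
Reactants: 11 2-bromo-3,5-bis(benzyloxy)-6-(hydroxymethyl)phenol; 7 (Z)-2-[7-{[3,4,5-tris(benzyloxy)benzoyl]oxy}-2,2-diphenyl-1,3-benzodioxol-5-yl]ethenyl 3,4,5-tris(benzyloxy)benzoate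
Product: 13 (2R,3R)-8-bromo-5,7-bis(benzyloxy)-2-[7-{[3,4,5-tris(benzyloxy)benzoyl]oxy}-2,2-diphenyl-1,3-benzodioxol-5-yl]-3,4-dihydro-2H-chromen-3-yl 3,4,5-tris(benzyloxy)benzoate, via o-quinone methide 12 (not isolated)
Conditions: 3,3'-bis(2,4,6-triisopropylphenyl)-1,1'-binaphthyl-2,2'-diyl hydrogen phosphate (10 mol%; enantiomer chosen for the (2R,3R) adduct), 5 Å MS, toluene, −20 °C to rt, 11 added slowly to 7 (1.5 equiv)
Reagents that add atoms: none
Why: Proposed new method: the chiral phosphoric acid dehydrates 11 to the o-quinone methide 12 and stays hydrogen-bonded to its carbonyl oxygen, which lowers the LUMO of the O1=C8a–C4a=C4 heterodiene so that the electron-rich Z-styrenyl ester 7 adds in a concerted but asynchronous inverse-electron-demand hetero-Diels–Alder reaction in which C4–C3 bonding runs ahead of O1–C2 bonding; the closest known reaction type is the chiral-phosphoric-acid-catalysed [4+2] cycloaddition of o-quinone methides, made in situ from o-hydroxybenzyl alcohols, with hydroxystyrenes, enamides and vinyl sulfides, which has not been shown for β-acyloxystyrenes or for a methide that is unsubstituted at its exocyclic carbon. Ring C closes as the six-membered ring of the [4+2] cycloaddition, suprafacial on both partners, and rearomatisation of ring A drives it. The 2,3-cis relation of C2 and C3 follows from the Z geometry of 7 in a stereospecific addition, and the absolute configuration (2R,3R) is to come from the catalyst, whose 3,3'-aryl walls sit next to the methide oxygen where C2 lands and so distinguish the aryl-bearing from the hydrogen-bearing face of the dienophile. The regioselectivity needed (CH2 to the acyloxy-bearing carbon, oxygen to the benzylic carbon) requires the styrene polarisation to beat the enol-ester polarisation, which is secured by the coplanar para-oxygen of the benzodioxole and by the weak donor power of an acyloxy group. Chemoselectivity against self-condensation is secured by the bromine at the position ortho to the phenol, by slow addition of 11 and by excess 7, and the low temperature is meant to keep the addition concerted so that the Z geometry is not lost through a free benzylic cation.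

Step 9
Reactants: 14 (−)-epicatechin
Product: 15 (2R,3R)-5,7,3',4'-tetra-O-benzylepicatechin
Conditions: BnBr, K2CO3, DMF, 0 °C to rt
Reagents that add atoms: benzyl bromide BrCc1ccccc1
Why: Williamson etherification under carbonate base alkylates the four phenols and leaves the much less acidic secondary 3-OH free without touching C2 or C3.

Step 10
Reactants: 15 (2R,3R)-5,7,3',4'-tetra-O-benzylepicatechin
Product: 16 (2R,3R,4S)-4-(2-ethoxyethoxy)-5,7,3',4'-tetra-O-benzylepicatechin (4β-alkoxy, trans to 3-OH)
Conditions: DDQ (2 equiv), 2-ethoxyethanol, CH2Cl2, rt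
Reagents that add atoms: 2-ethoxyethanol CCOCCO
Why: DDQ abstracts hydride from the benzylic C4 and the alcohol adds to the resulting quinone-methide cation on the face trans to the 3-OH, which sets the 4β-alkoxy group (oxidative benzylic etherification).

Step 11
Reactants: 16 (2R,3R,4S)-4-(2-ethoxyethoxy)-5,7,3',4'-tetra-O-benzylepicatechin
Product: 17 (2R,3R,4S)-8-bromo-4-(2-ethoxyethoxy)-5,7,3',4'-tetra-O-benzylepicatechin
Conditions: NBS (1.0 equiv), CH2Cl2, −40 to 0 °C
Reagents that add atoms: N-bromosuccinimide O=C1CCC(=O)N1Br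
Why: Electrophilic bromination of the phloroglucinol-type ring A should go to C8, the less hindered of its two open positions, and caps the most nucleophilic site of the electrophile against self-condensation.

Step 12
Reactants: 13 (2R,3R)-8-bromo-5,7-bis(benzyloxy)-2-[7-{[3,4,5-tris(benzyloxy)benzoyl]oxy}-2,2-diphenyl-1,3-benzodioxol-5-yl]-3,4-dihydro-2H-chromen-3-yl 3,4,5-tris(benzyloxy)benzoate; 17 (2R,3R,4S)-8-bromo-4-(2-ethoxyethoxy)-5,7,3',4'-tetra-O-benzylepicatechin
Product: 18 8-bromo-5,7,3',4'-tetra-O-benzylepicatechin-(4β→6)-[8-bromo-5,7-di-O-benzyl-4',5'-O-diphenylmethylene-epigallocatechin 3,3'-bis(3,4,5-tri-O-benzylgallate)]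
Conditions: Me3SiOTf (0.2 equiv), CH2Cl2, −78 to −30 °C; 17 added slowly to 13 (2 equiv), excess 13 recovered
Reagents that add atoms: none
Why: Lewis-acid ionisation of the 4-alkoxy group gives the flavan-4-yl cation, which is attacked in a Friedel–Crafts reaction by C6 of 13 (the only unsubstituted position of its ring A, since bromine blocks C8) from the face anti to the 3-OH, so that the new C4 stereocentre is 4β (3,4-trans).

Step 13
Reactants: 18 8-bromo-5,7,3',4'-tetra-O-benzylepicatechin-(4β→6)-[8-bromo-5,7-di-O-benzyl-4',5'-O-diphenylmethylene-epigallocatechin 3,3'-bis(3,4,5-tri-O-benzylgallate)]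
Product: 19 epicatechin-(4β→6)-epigallocatechin 3,3'-di-O-gallate (CNP0237700.1)
Conditions: H2 (1 atm), Pd(OH)2/C, NaOAc (2.5 equiv), THF/MeOH/H2O, rt
Reagents that add atoms: none
Why: Heterogeneous hydrogenolysis should cleave the twelve benzyl ethers and the diphenylmethylene ketal and reduce both aryl bromides while acetate buffers the hydrogen bromide, so that the interflavan bond, both gallate esters and all five stereocentres stay untouched.

**Compound list**
1 | 3,4,5-trihydroxybenzaldehyde | O=Cc1cc(O)c(O)c(O)c1 | starting material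
2 | 7-hydroxy-2,2-diphenyl-1,3-benzodioxole-5-carbaldehyde | O=Cc1cc(O)c2OC(c3ccccc3)(c3ccccc3)Oc2c1 | intermediate
3 | 6-ethynyl-2,2-diphenyl-1,3-benzodioxol-4-ol | C#Cc1cc(O)c2OC(c3ccccc3)(c3ccccc3)Oc2c1 | intermediate
4 | 3,4,5-tris(benzyloxy)benzoyl chloride | O=C(Cl)c1cc(OCc2ccccc2)c(OCc2ccccc2)c(OCc2ccccc2)c1 | starting material
5 | 6-ethynyl-2,2-diphenyl-1,3-benzodioxol-4-yl 3,4,5-tris(benzyloxy)benzoate | C#Cc1cc(OC(=O)c2cc(OCc3ccccc3)c(OCc3ccccc3)c(OCc3ccccc3)c2)c2OC(c3ccccc3)(c3ccccc3)Oc2c1 | intermediate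
6 | 3,4,5-tris(benzyloxy)benzoic acid | OC(=O)c1cc(OCc2ccccc2)c(OCc2ccccc2)c(OCc2ccccc2)c1 | starting material
7 | (Z)-2-[7-{[3,4,5-tris(benzyloxy)benzoyl]oxy}-2,2-diphenyl-1,3-benzodioxol-5-yl]ethenyl 3,4,5-tris(benzyloxy)benzoate | O=C(O/C=C\c1cc(OC(=O)c2cc(OCc3ccccc3)c(OCc3ccccc3)c(OCc3ccccc3)c2)c2OC(c3ccccc3)(c3ccccc3)Oc2c1)c1cc(OCc2ccccc2)c(OCc2ccccc2)c(OCc2ccccc2)c1 | intermediate
8 | 3,5-bis(benzyloxy)phenol | Oc1cc(OCc2ccccc2)cc(OCc2ccccc2)c1 | starting material
9 | 2-hydroxy-4,6-bis(benzyloxy)benzaldehyde | O=Cc1c(O)cc(OCc2ccccc2)cc1OCc1ccccc1 | intermediate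
10 | 3-bromo-2-hydroxy-4,6-bis(benzyloxy)benzaldehyde | O=Cc1c(O)c(Br)c(OCc2ccccc2)cc1OCc1ccccc1 | intermediate
11 | 2-bromo-3,5-bis(benzyloxy)-6-(hydroxymethyl)phenol | OCc1c(O)c(Br)c(OCc2ccccc2)cc1OCc1ccccc1 | intermediate
12 | 2-bromo-3,5-bis(benzyloxy)-6-methylidenecyclohexa-2,4-dien-1-one (o-quinone methide) | C=C1C(=O)C(Br)=C(OCc2ccccc2)C=C1OCc1ccccc1 | intermediate (not isolated)
13 | (2R,3R)-8-bromo-5,7-bis(benzyloxy)-2-[7-{[3,4,5-tris(benzyloxy)benzoyl]oxy}-2,2-diphenyl-1,3-benzodioxol-5-yl]-3,4-dihydro-2H-chromen-3-yl 3,4,5-tris(benzyloxy)benzoate | O=C(Oc1cc([C@H]2Oc3c(Br)c(OCc5ccccc5)cc(OCc5ccccc5)c3C[C@H]2OC(=O)c2cc(OCc5ccccc5)c(OCc5ccccc5)c(OCc5ccccc5)c2)cc4OC(c5ccccc5)(c5ccccc5)Oc14)c1cc(OCc2ccccc2)c(OCc2ccccc2)c(OCc2ccccc2)c1 | intermediate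
14 | (−)-epicatechin, (2R,3R) | C1c2c(O)cc(O)cc2O[C@H](c2ccc(O)c(O)c2)[C@@H]1O | starting material
15 | (2R,3R)-5,7,3',4'-tetra-O-benzylepicatechin | C1c2c(OCc3ccccc3)cc(OCc3ccccc3)cc2O[C@H](c2ccc(OCc3ccccc3)c(OCc3ccccc3)c2)[C@@H]1O | intermediate
16 | (2R,3R,4S)-4-(2-ethoxyethoxy)-5,7,3',4'-tetra-O-benzylepicatechin (4β) | CCOCCO[C@H]1c2c(OCc3ccccc3)cc(OCc3ccccc3)cc2O[C@H](c2ccc(OCc3ccccc3)c(OCc3ccccc3)c2)[C@@H]1O | intermediate
17 | (2R,3R,4S)-8-bromo-4-(2-ethoxyethoxy)-5,7,3',4'-tetra-O-benzylepicatechin (4β) | CCOCCO[C@H]1c2c(OCc3ccccc3)cc(OCc3ccccc3)c(Br)c2O[C@H](c2ccc(OCc3ccccc3)c(OCc3ccccc3)c2)[C@@H]1O | intermediate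
18 | 8-bromo-5,7,3',4'-tetra-O-benzylepicatechin-(4β→6)-[8-bromo-5,7-di-O-benzyl-4',5'-O-diphenylmethylene-epigallocatechin 3,3'-bis(3,4,5-tri-O-benzylgallate)]; both units 2R,3R, lower aryl at upper C4 β (trans to 3-OH) | O=C(Oc1cc([C@H]2Oc3c(Br)c(OCc5ccccc5)c([C@H]6c7c(OCc5ccccc5)cc(OCc5ccccc5)c(Br)c7O[C@H](c7ccc(OCc5ccccc5)c(OCc5ccccc5)c7)[C@@H]6O)c(OCc5ccccc5)c3C[C@H]2OC(=O)c2cc(OCc5ccccc5)c(OCc5ccccc5)c(OCc5ccccc5)c2)cc4OC(c5ccccc5)(c5ccccc5)Oc14)c1cc(OCc2ccccc2)c(OCc2ccccc2)c(OCc2ccccc2)c1 | intermediate
19 | epicatechin-(4β→6)-epigallocatechin 3,3'-di-O-gallate (CNP0237700.1) | O=C(Oc1cc([C@H]2Oc3cc(O)c([C@H]4c5c(O)cc(O)cc5O[C@H](c5ccc(O)c(O)c5)[C@@H]4O)c(O)c3C[C@H]2OC(=O)c2cc(O)c(O)c(O)c2)cc(O)c1O)c1cc(O)c(O)c(O)c1 | target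

**Step count**
Total steps: 13. Longest linear sequence: 7 (steps 1, 2, 3, 4, 8, 12, 13).

**Steps most likely to fail**

1. Step 8 (proposed new method). What may go wrong: the catalyst may not discriminate the two faces of the dienophile well enough; part of the reaction may run stepwise through a benzylic cation, with loss of the Z geometry and formation of the 2,3-trans ring; the methide may condense with itself instead of adding to 7. Fallback by known chemistry, with absolute configuration by resolution instead of catalyst control: starting from 11 and 7, the chiral acid is left out and the two are heated in toluene (110 °C, 4 Å MS). 12 then forms thermally and adds in the uncatalysed, concerted o-quinone methide/styrene hetero-Diels–Alder reaction, which should give the racemic cis adduct, that is 13 together with its mirror image, the (2S,3S) enantiomer of 13 F1. The racemate is coupled with enantiopure 17 under the conditions of step 12, which turns the two enantiomers into diastereomers, 18 and the dimer with the (2S,3S) lower unit F2; these are separated by chromatography and the route is rejoined at 18. The same separation would also remove any minor enantiomer carried through the main route.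

2. Step 12. What may go wrong: C6 of 13 is flanked by two benzyloxy groups and is no more nucleophilic than the open C6 of the electrophile and of the product, so self-condensation of 17 and over-alkylation of 18 may compete, and ionisation may be followed by slow capture. Fallback that removes every nucleophilic ring A position of the electrophile: starting from 17, a second bromination (NBS, 1.1 equiv, MeCN, rt) at C6 gives the 6,8-dibromo-4β-(2-ethoxyethoxy) electrophile F3. This is coupled with 13 in equimolar amount (Me3SiOTf, CH2Cl2, −40 to 0 °C) to the tribromo protected dimer F4, and hydrogenolysis of F4 under the conditions of step 13 (with more NaOAc) rejoins the route at 19.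

3. Step 13. What may go wrong: hydrogen bromide released by hydrodebromination may be buffered incompletely and cleave the interflavan bond, bromide may poison the catalyst and leave partly benzylated material, and under buffer the phenolic 3'-gallate may migrate to the neighbouring oxygen. Fallback that separates debromination from debenzylation: starting from 18, radical reduction with Bu3SnH (2.5 equiv) and azobisisobutyronitrile (cat.) in toluene at 90 °C removes both bromines and gives the bromine-free protected dimer F5. F5 is then hydrogenolysed without any base (H2, Pd(OH)2/C, THF/MeOH) and the route is rejoined at 19.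

**Further compounds**
F1 | step 8 | (2S,3S) enantiomer of 13 | O=C(Oc1cc([C@@H]2Oc3c(Br)c(OCc5ccccc5)cc(OCc5ccccc5)c3C[C@@H]2OC(=O)c2cc(OCc5ccccc5)c(OCc5ccccc5)c(OCc5ccccc5)c2)cc4OC(c5ccccc5)(c5ccccc5)Oc14)c1cc(OCc2ccccc2)c(OCc2ccccc2)c(OCc2ccccc2)c1
F2 | step 8 | diastereomer of 18 with the (2S,3S) lower unit | O=C(Oc1cc([C@@H]2Oc3c(Br)c(OCc5ccccc5)c([C@H]6c7c(OCc5ccccc5)cc(OCc5ccccc5)c(Br)c7O[C@H](c7ccc(OCc5ccccc5)c(OCc5ccccc5)c7)[C@@H]6O)c(OCc5ccccc5)c3C[C@@H]2OC(=O)c2cc(OCc5ccccc5)c(OCc5ccccc5)c(OCc5ccccc5)c2)cc4OC(c5ccccc5)(c5ccccc5)Oc14)c1cc(OCc2ccccc2)c(OCc2ccccc2)c(OCc2ccccc2)c1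
F3 | step 12 | (2R,3R,4S)-6,8-dibromo-4-(2-ethoxyethoxy)-5,7,3',4'-tetra-O-benzylepicatechin | CCOCCO[C@H]1c2c(OCc3ccccc3)c(Br)c(OCc3ccccc3)c(Br)c2O[C@H](c2ccc(OCc3ccccc3)c(OCc3ccccc3)c2)[C@@H]1O
F4 | step 12 | 6,8-dibromo analogue of 18 (tribromo protected dimer) | O=C(Oc1cc([C@H]2Oc3c(Br)c(OCc5ccccc5)c([C@H]6c7c(OCc5ccccc5)c(Br)c(OCc5ccccc5)c(Br)c7O[C@H](c7ccc(OCc5ccccc5)c(OCc5ccccc5)c7)[C@@H]6O)c(OCc5ccccc5)c3C[C@H]2OC(=O)c2cc(OCc5ccccc5)c(OCc5ccccc5)c(OCc5ccccc5)c2)cc4OC(c5ccccc5)(c5ccccc5)Oc14)c1cc(OCc2ccccc2)c(OCc2ccccc2)c(OCc2ccccc2)c1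
F5 | step 13 | bromine-free analogue of 18 | O=C(Oc1cc([C@H]2Oc3cc(OCc5ccccc5)c([C@H]6c7c(OCc5ccccc5)cc(OCc5ccccc5)cc7O[C@H](c7ccc(OCc5ccccc5)c(OCc5ccccc5)c7)[C@@H]6O)c(OCc5ccccc5)c3C[C@H]2OC(=O)c2cc(OCc5ccccc5)c(OCc5ccccc5)c(OCc5ccccc5)c2)cc4OC(c5ccccc5)(c5ccccc5)Oc14)c1cc(OCc2ccccc2)c(OCc2ccccc2)c(OCc2ccccc2)c1
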